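**Assumption:** the target has no stereocentres and no E/Z-stereogenic double bonds (it is achiral), so "single enantiomer" is taken to mean the constitution exactly as drawn. No step in the route has to set or preserve a stereocentre.

## Retrosynthetic overview

1. Target ⇐ removal of four MOM ethers ⇐ flavonol 15 ⇐ Algar–Flynn–Oyamada oxidative cyclisation of chalcone 14. The pyranone C ring is the only ring formed, and it is formed last.
2. Chalcone 14 ⇐ Claisen–Schmidt condensation of A-ring acetophenone 5 with B-ring aldehyde 13. Both aromatic rings are purchased.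
3. A ring: the 8-(1,1-dimethylallyl) group comes from an aromatic Claisen rearrangement of a 4-O-prenyl ether of phloroacetophenone (para position blocked, chelation directs to C3).
4. B ring: the 3'-prenyl comes from Claisen rearrangement of a 4-O-(1,1-dimethylallyl) ether. The 2'-prenyl comes from the proposed new step, a transient-imine-directed Rh(III) ortho-C–H prenylation of a 3,4-dioxygenated benzaldehyde.

## Route

### Part A – A-ring ketone

**Step 1**
Reactants: 1, 2',4',6'-trihydroxyacetophenone
Product: 2, 1-[2,6-dihydroxy-4-(3-methylbut-2-enyloxy)phenyl]ethanone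
Conditions: prenyl bromide (1.05 equiv), K2CO3 (1.1 equiv), acetone, reflux
Reagents that add atoms: prenyl bromide, CC(C)=CCBr
Why: Williamson etherification occurs at the most acidic, non-chelated 4-OH, while the two ketone-chelated OH groups stay free under weak base.

**Step 2**
Reactants: 2
Product: 3, 1-[2-hydroxy-6-(methoxymethoxy)-4-(3-methylbut-2-enyloxy)phenyl]ethanone
Conditions: MOMCl (1.1 equiv), i-Pr2NEt, CH2Cl2, 0 °C → rt
Reagents that add atoms: chloromethyl methyl ether, COCCl
Why: the two OH groups are symmetry-equivalent, and after the first MOM etherification the remaining OH is held in a strong H-bond to the ketone, so mono-protection stops cleanly.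

**Step 3**
Reactants: 3
Product: 4, 1-[2,4-dihydroxy-6-(methoxymethoxy)-3-(2-methylbut-3-en-2-yl)phenyl]ethanone
Conditions: PhNEt2, 180–185 °C, sealed tube, 2–3 h
Reagents that add atoms: none
Why: aromatic Claisen [3,3] rearrangement with allyl inversion gives the 1,1-dimethylallyl group ortho to O-4 (para is blocked by the acetyl), and chelation of the 2-OH to the ketone fixes C3=C4 so migration goes to C3, not to C5 beside the bulkier OMOM.

**Step 4**
Reactants: 4
Product: 5, 1-[2-hydroxy-4,6-bis(methoxymethoxy)-3-(2-methylbut-3-en-2-yl)phenyl]ethanone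
Conditions: MOMCl (1.2 equiv), i-Pr2NEt, CH2Cl2, 0 °C → rt
Reagents that add atoms: chloromethyl methyl ether, COCCl
Why: MOM etherification is selective for the free 4-OH, because the 2-OH is chelated to the ketone and flanked by the tertiary alkyl group.

### Part B – B-ring aldehyde

**Step 5**
Reactants: 6, 3,4-dihydroxybenzaldehyde
Product: 7, 4-hydroxy-3-(methoxymethoxy)benzaldehyde
Conditions: NaH (2.2 equiv), DMF, 0 °C; then MOMCl (1.0 equiv), −20 → 0 °C
Reagents that add atoms: chloromethyl methyl ether, COCCl
Why: in the catecholate dianion the 3-oxide is not conjugated to the aldehyde and is the more nucleophilic, so one equivalent of MOMCl alkylates O-3 (regioselective dianion mono-O-alkylation).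

**Step 6**
Reactants: 7
Product: 8, 3-(methoxymethoxy)-4-(triisopropylsilyloxy)benzaldehyde
Conditions: TIPSCl, imidazole, DMF, rt
Reagents that add atoms: triisopropylsilyl chloride, CC(C)[Si](Cl)(C(C)C)C(C)C
Why: standard phenol silylation gives a temporary 4-O group that is orthogonal to MOM and inert to the C–H activation conditions.

**Step 7 (proposed new transformation)**
Reactants: 8
Product: 9, 5-(methoxymethoxy)-2-(3-methylbut-2-enyl)-4-(triisopropylsilyloxy)benzaldehyde
Conditions: [Cp*RhCl2]2 (2.5 mol%), AgSbF6 (10 mol%), 3,5-(CF3)2C6H3NH2 (30 mol%), NaOPiv (20 mol%), PivOH (50 mol%), tert-butyl (2-methylbut-3-en-2-yl) carbonate (1.5 equiv), DCE, 50 °C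
Reagents that add atoms: tert-butyl (2-methylbut-3-en-2-yl) carbonate, C=CC(C)(C)OC(=O)OC(C)(C)C (commercial, or one step from 2-methylbut-3-en-2-ol and Boc2O)
Why: Proposed new method: the aniline condenses reversibly with the aldehyde to a transient N-aryl imine that directs pivalate-assisted cyclometalation by Cp*Rh(III) at the less hindered ortho C–H (C6; C2 is flanked by OMOM), the aryl–Rh bond inserts the terminal alkene of the tertiary allylic carbonate with aryl going to CH2, and β-oxygen elimination of tert-butyl carbonate (→ CO2 + t-BuOH, overall redox- and proton-neutral) releases the linear prenyl arene before transimination returns the aldehyde and the amine; mono-selectivity follows from 1.5 equiv of carbonate and the hindered second ortho site; the closest known reaction types are Cp*Rh(III)/Cp*Co(III) C–H allylation and prenylation with allylic carbonates under permanent N-directing groups, and Rh(III)/Ir(III) transient-imine-directed ortho-C–H functionalisation of benzaldehydes (e.g. amidation), which have not been combined to prenylate a benzaldehyde.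

**Step 8**
Reactants: 9
Product: 10, 4-hydroxy-5-(methoxymethoxy)-2-(3-methylbut-2-enyl)benzaldehyde
Conditions: TBAF (1.1 equiv), AcOH (1.1 equiv), THF, 0 °C
Reagents that add atoms: none
Why: fluoride-mediated cleavage of the aryl silyl ether leaves the MOM ether, aldehyde and prenyl group untouched.

**Step 9**
Reactants: 10
Product: 11, 5-(methoxymethoxy)-4-[(2-methylbut-3-en-2-yl)oxy]-2-(3-methylbut-2-enyl)benzaldehyde
Conditions: tert-butyl (2-methylbut-3-en-2-yl) carbonate (1.5 equiv), Pd(PPh3)4 (5 mol%), THF, 0 °C
Reagents that add atoms: tert-butyl (2-methylbut-3-en-2-yl) carbonate, C=CC(C)(C)OC(=O)OC(C)(C)C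
Why: Pd-catalysed decarboxylative allylic etherification (Tsuji–Trost type) in which the phenoxide attacks the more substituted terminus of the π-prenyl-Pd complex under kinetic control (low temperature, short time) to give the tertiary aryl ether.

**Step 10**
Reactants: 11
Product: 12, 4-hydroxy-5-(methoxymethoxy)-2,3-bis(3-methylbut-2-enyl)benzaldehyde
Conditions: toluene, 110 °C, sealed tube
Reagents that add atoms: none
Why: aromatic Claisen [3,3] rearrangement with allyl inversion converts O–CMe2–CH=CH2 into C–CH2–CH=CMe2 at C3, the only free ortho position of O-4 (C5 carries OMOM), and the ring then re-aromatises by tautomerisation.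

**Step 11**
Reactants: 12
Product: 13, 4,5-bis(methoxymethoxy)-2,3-bis(3-methylbut-2-enyl)benzaldehyde
Conditions: MOMCl (1.5 equiv), i-Pr2NEt, CH2Cl2, 0 °C → rt
Reagents that add atoms: chloromethyl methyl ether, COCCl
Why: MOM etherification of the acidic para-formyl phenol, which must be masked so the aldehyde stays electrophilic in the aldol step.

### Part C – Union and completion

**Step 12**
Reactants: 5 and 13
Product: 14, (E)-1-[2-hydroxy-4,6-bis(methoxymethoxy)-3-(2-methylbut-3-en-2-yl)phenyl]-3-[4,5-bis(methoxymethoxy)-2,3-bis(3-methylbut-2-enyl)phenyl]prop-2-en-1-one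
Conditions: KOH (excess), EtOH, rt, 24–48 h
Reagents that add atoms: none
Why: Claisen–Schmidt aldol condensation of the methyl ketone with the non-enolisable aldehyde, with E1cB dehydration giving the thermodynamic E-enone; MOM ethers and all three alkenes are base-stable.

**Step 13**
Reactants: 14
Product: 15, 2-[4,5-bis(methoxymethoxy)-2,3-bis(3-methylbut-2-enyl)phenyl]-3-hydroxy-5,7-bis(methoxymethoxy)-8-(2-methylbut-3-en-2-yl)-4H-chromen-4-one
Conditions: 30% H2O2, 2 M NaOH, MeOH/THF, 0 °C → rt
Reagents that add atoms: hydrogen peroxide, OO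
Why: Algar–Flynn–Oyamada reaction, in which the 2'-phenoxide closes onto the enone β-carbon and alkaline peroxide oxidises the resulting enolate to the 3-hydroxyflavone; nucleophilic HOO⁻ does not touch the isolated prenyl and vinyl alkenes.

**Step 14**
Reactants: 15
Product: 16, Broussoflavonol C, 2-[4,5-dihydroxy-2,3-bis(3-methylbut-2-enyl)phenyl]-3,5,7-trihydroxy-8-(2-methylbut-3-en-2-yl)-4H-chromen-4-one
Conditions: 3 M aq. HCl, MeOH/THF, 45 °C
Reagents that add atoms: none
Why: mild acid hydrolysis of the four phenolic MOM acetals, kept at moderate temperature so the ortho-prenyl phenol does not cyclise to a chroman.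

## Compound list

1 | 2',4',6'-trihydroxyacetophenone | CC(=O)c1c(O)cc(O)cc1O | starting material
2 | 1-[2,6-dihydroxy-4-(3-methylbut-2-enyloxy)phenyl]ethanone | CC(=O)c1c(O)cc(OCC=C(C)C)cc1O | intermediate
3 | 1-[2-hydroxy-6-(methoxymethoxy)-4-(3-methylbut-2-enyloxy)phenyl]ethanone | CC(=O)c1c(O)cc(OCC=C(C)C)cc1OCOC | intermediate
4 | 1-[2,4-dihydroxy-6-(methoxymethoxy)-3-(2-methylbut-3-en-2-yl)phenyl]ethanone | CC(=O)c1c(O)c(C(C)(C)C=C)c(O)cc1OCOC | intermediate
5 | 1-[2-hydroxy-4,6-bis(methoxymethoxy)-3-(2-methylbut-3-en-2-yl)phenyl]ethanone | CC(=O)c1c(O)c(C(C)(C)C=C)c(OCOC)cc1OCOC | intermediate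
6 | 3,4-dihydroxybenzaldehyde | O=Cc1ccc(O)c(O)c1 | starting material
7 | 4-hydroxy-3-(methoxymethoxy)benzaldehyde | O=Cc1ccc(O)c(OCOC)c1 | intermediate
8 | 3-(methoxymethoxy)-4-(triisopropylsilyloxy)benzaldehyde | O=Cc1ccc(O[Si](C(C)C)(C(C)C)C(C)C)c(OCOC)c1 | intermediate
9 | 5-(methoxymethoxy)-2-(3-methylbut-2-enyl)-4-(triisopropylsilyloxy)benzaldehyde | O=Cc1cc(OCOC)c(O[Si](C(C)C)(C(C)C)C(C)C)cc1CC=C(C)C | intermediate
10 | 4-hydroxy-5-(methoxymethoxy)-2-(3-methylbut-2-enyl)benzaldehyde | O=Cc1cc(OCOC)c(O)cc1CC=C(C)C | intermediate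
11 | 5-(methoxymethoxy)-4-[(2-methylbut-3-en-2-yl)oxy]-2-(3-methylbut-2-enyl)benzaldehyde | O=Cc1cc(OCOC)c(OC(C)(C)C=C)cc1CC=C(C)C | intermediate
12 | 4-hydroxy-5-(methoxymethoxy)-2,3-bis(3-methylbut-2-enyl)benzaldehyde | O=Cc1cc(OCOC)c(O)c(CC=C(C)C)c1CC=C(C)C | intermediate
13 | 4,5-bis(methoxymethoxy)-2,3-bis(3-methylbut-2-enyl)benzaldehyde | O=Cc1cc(OCOC)c(OCOC)c(CC=C(C)C)c1CC=C(C)C | intermediate
14 | (E)-chalcone from 5 and 13 | C=CC(C)(C)c1c(O)c(C(=O)/C=C/c2cc(OCOC)c(OCOC)c(CC=C(C)C)c2CC=C(C)C)c(OCOC)cc1OCOC | intermediate
15 | 5,7,4',5'-tetra-O-MOM Broussoflavonol C | C=CC(C)(C)c1c(OCOC)cc(OCOC)c2c(=O)c(O)c(-c3cc(OCOC)c(OCOC)c(CC=C(C)C)c3CC=C(C)C)oc12 | intermediate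
16 | Broussoflavonol C | C=CC(C)(C)c1c(O)cc(O)c2c(=O)c(O)c(-c3cc(O)c(O)c(CC=C(C)C)c3CC=C(C)C)oc12 | target

## Summary

**Total step count:** 14

**Longest linear sequence:** 10 steps (6 → 13 via steps 5–11, then steps 12–14)

**Three steps most likely to fail, with fallbacks**

1. **Step 7 (proposed new Rh(III) transient-imine C–H prenylation).** Risks are low conversion, reaction at C2, double prenylation, or cyclisation of the ortho-prenyl imine. Fallback with known chemistry: brominate 8 at C6 (NBS, MeCN; para to OMOM), then Stille-couple the aryl bromide with tributyl(3-methylbut-2-enyl)stannane (Pd(PPh3)4, CsF, DMF) to reach 9.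

2. **Step 13 (Algar–Flynn–Oyamada).** The 6'-alkoxy group and the ortho-substituted B ring may divert the reaction to the aurone. Fallback: oxidise 13 to the benzoic acid (Pinnick, excess 2-methyl-2-butene), esterify the 2-OH of 5, carry out a Baker–Venkataraman rearrangement and cyclodehydrate to the flavone, then install the 3-OH by C3-lithiation (LDA, −78 °C), B(OMe)3 and H2O2.

3. **Step 3 (A-ring Claisen).** Risks are C3/C5 regioselectivity and follow-on cyclisation of the ortho-(1,1-dimethylallyl)phenol at 180 °C. Fallback: run the Claisen on symmetric diol 2, where both ortho positions are equivalent and para is blocked, so only 3-(1,1-dimethylallyl)phloroacetophenone can form. Then differentiate by sterics with MOMCl (2.2 equiv), which protects the unhindered 4- and 6-OH and leaves the hindered, chelated 2-OH free, converging on 5.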